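The vessel is closed, stirred and held at one temperature, and it takes a charge of substrate and partner; earlier runs give what is known so far.

| setting | zeta | alpha | theta | Saturday's | Wednesday's |
|---|---|---|---|---|---|
| substrate | 1.5 M | 2.4 M | 1.1 M | 1.1 M | 1.1 M |
| partner | 0.88 M | 0.88 M | 1.8 M | 0.880 M | 0.880 M |
| remark | run made earlier | run made earlier | run made earlier |  |  |
| time |  |  |  | 1.0 h | 3.0 h |

| run | time / min | target / % | homo product / % | isomer of the product / % | substrate / % |
|---|---|---|---|---|---|
| zeta | 15.0 | 10.8 | 2.2 | 1.6 | 80.8 |
| zeta | 30.0 | 16.2 | 5.7 | 6.9 | 64.6 |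
| zeta | 40.0 | 17.3 | 6.6 | 9.6 | 56.7 |
| zeta | 60.0 | 18.9 | 12.4 | 16.7 | 42.7 |
| zeta | 80.0 | 19.4 | 16.5 | 25.6 | 30.4 |
| alpha | 6.00 | 1.5 | 0 | 0 | 93.1 |
| alpha | 20.0 | 11.1 | 5.6 | 1.8 | 77.4 |
| alpha | 30.0 | 15.4 | 8.3 | 6.3 | 64.2 |
| alpha | 50.0 | 16.3 | 14.4 | 12.2 | 49.0 |
| alpha | 80.0 | 11.5 | 26.0 | 21.2 | 30.6 |
| theta | 15.0 | 14.2 | 0 | 2.5 | 78.6 |
| theta | 30.0 | 23.1 | 1.3 | 9.3 | 64.7 |
| theta | 40.0 | 24.4 | 1.7 | 14.9 | 57.5 |
| theta | 60.0 | 25.9 | 0.4 | 26.3 | 41.1 |
| theta | 80.0 | 25.9 | 0.6 | 36.9 | 32.3 |

(scatter of a reading: 1 percentage point)

- percent here means substrate units held: one homo product counts as two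

- which of these there is most of at the end, counted by the substrate in it, Saturday's (isomer of the product / substrate / homo product / target)
- which of these there is most of at the end, counted by the substrate in it, Wednesday's (isomer of the product / substrate / homo product / target)
- how much there is at the end of the one of these that leads, in percent of the substrate charged: Saturday's
- how much there is at the end of the one of these that leads, in percent of the substrate charged: Wednesday's

At 80.0 min the substrate stands at 30.4%, 30.6% and 32.3% in the zeta, alpha and theta runs, although its charge runs from 1.1 M to 2.4 M and the partner's from 0.88 M to 1.8 M. That is the mark of first-order decay: the amount left is the charge times the exponential of minus a constant times the time. The mean of those readings gives 0.0146 /min, the decay constant, the share of the remaining substrate lost per minute.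

So Saturday's should keep 41.6% of its substrate and Wednesday's 7.22%. In the theta run, isomer reads 26.3% at 60.0 min, less than the substrate reckoned for Saturday's, so substrate should lead Saturday's. The zeta run has Wednesday's partner charge, and at 80.0 min it reads 25.6% of isomer, 19.4% of target and 16.5% of homo product; with substrate reckoned at 7.22% for Wednesday's, isomer should lead Wednesday's, but this reckoning puts no figure on it.

The forecast, holding that “Substrate decay is first order and nearly the same in all three runs”, names substrate for Saturday's at 42% (range 39.5% to 44.5%) and isomer of the product for Wednesday's at 62% (range 55% to 68%).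

The flask gives substrate at 42.4% on Saturday's and isomer of the product at 58.5% on Wednesday's, both inside those ranges.

    substrate → intermediate (k = 0.0140 /min)
    partner + intermediate → target (k = 0.210 /M/min)
    2 intermediate → homo product (k = 0.210 /M/min)
    substrate + intermediate → side product (k = 0.00520 /M/min)
    target ⇌ isomer of the product (K = 24.0, k = 0.0230 /min)

The longer time is the main reason that Wednesday's substrate stands at 7.68% against 42.4% on Saturday's, close to the 7.22% and 41.6% reckoned from the decay constant. Substrate and isomer stand equal at 1.38 h, which Saturday's has not reached and Wednesday's has passed, so the two leads of the forecast lie on either side of that time. Saturday's flask left until 1.5 h holds 27.6% of substrate, against 26.9% from the constant, and 33.7% of isomer.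

The data are simulated for substances that don't exist; noise was put on by code.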